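Germacrane numbering is used. Retrosynthetic cuts, in order: the acyl–O bonds of the C13 acetate and the C3 tiglate, then C3–C4 of the ten-membered ring, then C7–C8, C11–C12 and O–C12 of the butenolide in one operation.
The last cut rests on the lactone ring (ring O, C12, C11, C7, C6). Its C7=C11 bond is tetrasubstituted, with the C8 chain on C7 and the C13 oxymethyl group on C11, and its only stereocentre is the oxygen-bearing C6. The ring therefore maps onto an alkynol C6(OH)–C7≡C11–C13, a C8 carbanion and CO2 (C12).
Forward: fragment A (C4–C7, C11, C13, C15; alkynol with an E-alkenylstannane at C4) and fragment B (C8–C10, C14, C1–C3; Z-homoallylic Grignard reagent) are built separately. Their union with CO2 closes the butenolide first, a Nozaki–Hiyama–Kishi reaction closes the ten-membered ring second, and the two esters come last.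
Stereochemistry: C6 (R) from a Midland reduction of an ynone; C3 (S) from a Corey–Bakshi–Shibata reduction of the macrocyclic enone; C4=C5 (E) from a syn stannylcupration; C1=C10 (Z) from the ring of a Birch diene; the tigloyl group from tiglic acid.
Spectator groups: tin at C4, because I2 exchanges it for iodine faster than it attacks the C1=C10 alkene; a silyl ether at C3, so that the labile β,γ-unsaturated aldehyde exists for one step only; a triisopropylsilyl ether at C13, too bulky to bind magnesium or to leave.

Key step: step 12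

Assumption: in the oxazaborolidine reduction of the macrocyclic enone the α-methylalkenyl arm (C4) is taken as the large and the C2 methylene as the small substituent, as for acyclic α-substituted enones; the configurations at C6 and C3 would be confirmed by Mosher ester analysis.

Step 1
Reactants: 1 propargyl alcohol (prop-2-yn-1-ol)
Product: 2 triisopropyl(prop-2-yn-1-yloxy)silane
Conditions: TIPSCl, imidazole, CH2Cl2, 0 °C → rt
Reagents that add atoms: triisopropylsilyl chloride, CC(C)[Si](Cl)(C(C)C)C(C)C
Why: Imidazole-promoted O-silylation of a primary alcohol is routine, and the triisopropylsilyl group is chosen because this oxygen (C13) must later sit next to an alkenylmagnesium centre without binding the metal or being expelled.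

Step 2
Reactants: 3 ethyl but-2-ynoate
Product: 5 ethyl (E)-3-(tributylstannyl)but-2-enoate, via alkenylcopper adduct 4 (not isolated)
Conditions: Bu3SnH, LiN(i-Pr)2, THF, 0 °C; CuBr·SMe2, −78 °C; 3, MeOH, −78 °C
Reagents that add atoms: tributyltin hydride, CCCC[SnH](CCCC)CCCC
Why: Stannylcupration of an alkynoate is a syn addition with tin going to the β-carbon (C4), and protonation of the first-formed adduct 4 by methanol at −78 °C, before it can isomerise through the allenolate, should give the E ester with tin trans to the carbonyl carbon, which is the C4=C5 geometry of the target.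

Step 3
Reactants: 5 ethyl (E)-3-(tributylstannyl)but-2-enoate
Product: 6 (E)-N-methoxy-N-methyl-3-(tributylstannyl)but-2-enamide
Conditions: MeNH(OMe)·HCl, i-PrMgCl, THF, −20 → 0 °C
Reagents that add atoms: N,O-dimethylhydroxylamine hydrochloride, CNOC.Cl
Why: Weinreb amide formation by attack of the chloromagnesium amide of N,O-dimethylhydroxylamine on the ester runs below 0 °C and touches neither the C–Sn bond nor the alkene geometry.

Step 4
Reactants: 2 triisopropyl(prop-2-yn-1-yloxy)silane; 6 (E)-N-methoxy-N-methyl-3-(tributylstannyl)but-2-enamide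
Product: 9 (E)-2-(tributylstannyl)-7-(triisopropylsilyloxy)hept-2-en-5-yn-4-one, via lithium acetylide 7 (not isolated), via tetrahedral lithium adduct 8 (not isolated)
Conditions: 2 (1.1 equiv), n-BuLi (1.0 equiv), THF, −78 °C; 6, −78 → −30 °C; AcOH, −78 °C
Reagents that add atoms: none
Why: Acylation of lithium acetylide 7 by a Weinreb amide stops at the ketone stage because the chelated adduct 8 holds until the quench, and cold acetic acid protonates the released amine before it can add to the ynone.

Step 5
Reactants: 9 (E)-2-(tributylstannyl)-7-(triisopropylsilyloxy)hept-2-en-5-yn-4-one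
Product: 11 (2E,4R)-2-(tributylstannyl)-7-(triisopropylsilyloxy)hept-2-en-5-yn-4-ol, via borinate ester 10 (not isolated)
Conditions: (R)-Alpine-Borane (B-isopinocampheyl-9-borabicyclo[3.3.1]nonane from (+)-α-pinene, 2 equiv), neat, rt; HOCH2CH2NH2, Et2O, 0 °C
Reagents that add atoms: none
Why: Midland reduction, in which the pinanyl β-hydrogen passes to the carbonyl carbon through a six-membered boat-like transition state with the slim alkynyl arm next to the pinane methyl group and the bulkier alkenyl arm pointing away, the same arrangement that turns simple alk-1-yn-3-ones into (R)-alkynols with this enantiomer of the reagent, so C6 should be set as R.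

Step 6
Reactants: 12 4-methylanisole
Product: 13 1-methoxy-4-methylcyclohexa-1,4-diene
Conditions: Li, NH3(l), t-BuOH, THF, −78 → −33 °C
Reagents that add atoms: none
Why: Birch reduction of an arene with two donor substituents in a para relationship leaves both on alkene carbons, so the 1,4-diene forms with the future C1=C10 bond held cis inside the six-membered ring.

Step 7
Reactants: 13 1-methoxy-4-methylcyclohexa-1,4-diene
Product: 16 methyl (Z)-6-hydroxy-4-methylhex-3-enoate, via methoxy hydroperoxide 14 (not isolated), via aldehyde ester 15 (not isolated)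
Conditions: O3 (1.0 equiv), CH2Cl2–MeOH, −78 °C; Me2S, −78 °C → rt; NaBH4, 0 °C
Reagents that add atoms: ozone, [O-][O+]=O
Why: Ozone attacks the electron-rich enol ether far faster than the trialkyl alkene, so one equivalent cleaves only C(OMe)=CH (chemoselective ozonolysis, methanol trapping to 14, Me2S reduction to 15), the two ends emerge differentiated as ester (C3) and aldehyde (C8), NaBH4 reduces only the aldehyde, and the Z geometry is inherited from the ring.

Step 8
Reactants: 16 methyl (Z)-6-hydroxy-4-methylhex-3-enoate
Product: 17 methyl (Z)-6-bromo-4-methylhex-3-enoate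
Conditions: CBr4, PPh3, CH2Cl2, 0 °C
Reagents that add atoms: carbon tetrabromide, BrC(Br)(Br)Br
Why: The Appel reaction replaces a primary hydroxyl by bromide under neutral conditions that do not move the β,γ-double bond into conjugation with the ester.

Step 9
Reactants: 17 methyl (Z)-6-bromo-4-methylhex-3-enoate
Product: 18 (Z)-6-bromo-4-methylhex-3-en-1-ol
Conditions: i-Bu2AlH (2.2 equiv), CH2Cl2, −78 → 0 °C; aq potassium sodium tartrate
Reagents that add atoms: none
Why: Ester reduction by i-Bu2AlH reaches the primary alcohol at low temperature without reducing the primary bromide or isomerising the alkene.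

Step 10
Reactants: 18 (Z)-6-bromo-4-methylhex-3-en-1-ol
Product: 19 (Z)-[(6-bromo-4-methylhex-3-en-1-yl)oxy](tert-butyl)dimethylsilane
Conditions: TBSCl, imidazole, CH2Cl2, rt
Reagents that add atoms: tert-butyldimethylsilyl chloride, CC(C)(C)[Si](C)(C)Cl
Why: Standard silylation masks the C3 oxygen with a group that tolerates magnesium and can later be removed in the presence of the larger triisopropylsilyl ether.

Step 11
Reactants: 19 (Z)-[(6-bromo-4-methylhex-3-en-1-yl)oxy](tert-butyl)dimethylsilane
Product: 20 [(3Z)-6-(tert-butyldimethylsilyloxy)-3-methylhex-3-en-1-yl]magnesium bromide (titrated ether solution)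
Conditions: Mg turnings, Et2O, reflux
Reagents that add atoms: magnesium, [Mg]
Why: Grignard formation from a primary alkyl bromide in ether is routine, silyl ethers are inert to it, and an open-chain homoallylic Grignard reagent with a trisubstituted alkene keeps its structure and geometry because closure to the cyclopropylcarbinyl isomer would give a less stable secondary organomagnesium.

Step 12
Reactants: 11 (2E,4R)-2-(tributylstannyl)-7-(triisopropylsilyloxy)hept-2-en-5-yn-4-ol; 20 [(3Z)-6-(tert-butyldimethylsilyloxy)-3-methylhex-3-en-1-yl]magnesium bromide; 21 carbon dioxide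
Product: 26 (5R)-4-[(3Z)-6-(tert-butyldimethylsilyloxy)-3-methylhex-3-en-1-yl]-5-[(1E)-2-(tributylstannyl)prop-1-en-1-yl]-3-[(triisopropylsilyloxy)methyl]furan-2(5H)-one, via bromomagnesium alkoxide 22 (not isolated), via oxamagnesacycle 23 (not isolated), via magnesium carboxylate 24 (not isolated), via hydroxy acid 25 (not isolated)
Conditions: 11, MeMgBr (1.0 equiv), Et2O, 0 °C; CuI (0.3 equiv), 20 (2.5 equiv), Et2O–toluene, −10 °C → rt; CO2 (dry gas), −20 °C → rt; 10 % aq citric acid, 0 °C
Reagents that add atoms: none
Why: Methylmagnesium bromide first turns 11 into alkoxide 22 so that none of reagent 20 is spent on the O–H bond; the alkylcopper species made from 20 and CuI then adds to the alkoxide-bound alkyne, C8 going to the near alkyne carbon C7 and the metal to C11 from the opposite side, which is the copper-assisted anti-carbomagnesiation of propargylic alcohols, a known reaction type that includes the CO2 quench to butenolides. The outcome is the five-membered oxamagnesacycle 23 (O, C6, C7, C11, Mg), whose C11–Mg bond takes up CO2 with retention and forms C11–C12 in carboxylate 24. Because the addition is anti, the carboxyl group and the C6 oxygen lie on the same side of C7=C11 in hydroxy acid 25, and mild acid closes O–C12 by a 5-exo-trig addition–elimination at the carboxyl carbon, so the geometry of the tetrasubstituted alkene is fixed by the ring. No stereocentre is created, and C6, set in step 5, has no bond broken and keeps its R configuration. The step needs regioselectivity (C8 to C7, not C11) and chemoselectivity (no expulsion of the C13 oxygen from the β-oxygenated alkenylmagnesium): the first is secured by the C6 alkoxide as the only group able to hold magnesium, the second by the bulky, weakly basic triisopropylsilyl ether, which is a poor ligand and a poor leaving group. The alkenylstannane with tin on a fully substituted carbon, the Z alkene and both silyl ethers should not react with alkylmagnesium or alkylcopper species in ether, and citric acid is weak enough to spare the C–Sn bond.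

Step 13
Reactants: 26 butenolide with stannane and both silyl ethers
Product: 27 (5R)-4-[(3Z)-6-(tert-butyldimethylsilyloxy)-3-methylhex-3-en-1-yl]-5-[(1E)-2-iodoprop-1-en-1-yl]-3-[(triisopropylsilyloxy)methyl]furan-2(5H)-one
Conditions: I2 (1.0 equiv), CH2Cl2, −78 → 0 °C
Reagents that add atoms: iodine, II
Why: Iododestannylation is an ipso substitution with retention that is complete within minutes at low temperature, so one equivalent of I2 is used up by the C–Sn bond before it can add to the C1=C10 alkene.

Step 14
Reactants: 27 alkenyl iodide with both silyl ethers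
Product: 28 (5R)-4-[(3Z)-6-hydroxy-3-methylhex-3-en-1-yl]-5-[(1E)-2-iodoprop-1-en-1-yl]-3-[(triisopropylsilyloxy)methyl]furan-2(5H)-one
Conditions: pyridinium p-toluenesulfonate (0.2 equiv), MeOH, rt
Reagents that add atoms: none
Why: Acid-catalysed methanolysis of silyl ethers is governed by the bulk at silicon, so the primary tert-butyldimethylsilyl ether is cleaved selectively while the triisopropylsilyl ether, the lactone and the alkenyl iodide remain.

Step 15
Reactants: 28 primary alcohol (C3–OH)
Product: 29 (3Z)-6-{(2R)-2-[(1E)-2-iodoprop-1-en-1-yl]-5-oxo-4-[(triisopropylsilyloxy)methyl]-2,5-dihydrofuran-3-yl}-4-methylhex-3-enal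
Conditions: Dess–Martin periodinane, NaHCO3, CH2Cl2, 0 °C
Reagents that add atoms: none
Why: Buffered Dess–Martin oxidation gives β,γ-unsaturated aldehydes without acid or base strong enough to shift the double bond, and the aldehyde is carried on at once.

Step 16
Reactants: 29 iodo aldehyde
Product: 31 (6R)-3-hydroxy-13-(triisopropylsilyloxy)germacra-1(10)Z,4E,7(11)-trien-12,6-olide as a mixture of C3 epimers, via alkenylchromium species 30 (not isolated)
Conditions: CrCl2 (10 equiv), NiCl2 (1 mol % of the CrCl2), degassed DMSO–THF, slow addition to 0.002 M, rt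
Reagents that add atoms: none
Why: Nozaki–Hiyama–Kishi reaction, in which nickel-catalysed insertion gives alkenylchromium 30 with retention of the E geometry, this reagent adds to the aldehyde and ignores the lactone, high dilution favours the ten-membered ring (a ring size for which this closure is known), and the C3 configuration is left open here because it is fixed in steps 17 and 18.

Step 17
Reactants: 31 macrocyclic allylic alcohol (C3 epimers)
Product: 32 (6R)-3-oxo-13-(triisopropylsilyloxy)germacra-1(10)Z,4E,7(11)-trien-12,6-olide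
Conditions: Dess–Martin periodinane, NaHCO3, CH2Cl2, 0 °C
Reagents that add atoms: none
Why: Dess–Martin oxidation of the allylic alcohol merges both C3 epimers into one enone under buffered conditions that avoid enolisation towards C2 or C6.

Step 18
Reactants: 32 macrocyclic enone
Product: 33 (3S,6R)-3-hydroxy-13-(triisopropylsilyloxy)germacra-1(10)Z,4E,7(11)-trien-12,6-olide
Conditions: (R)-2-methyl-CBS-oxazaborolidine [(3aR)-1-methyl-3,3-diphenyltetrahydro-3H-pyrrolo[1,2-c][1,3,2]oxazaborole] (0.3 equiv), catecholborane, toluene, −78 °C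
Reagents that add atoms: none
Why: Corey–Bakshi–Shibata reduction, in which the ketone binds to the catalyst boron through the lone pair on the side of the small C2 methylene, hydride from the coordinated borane reaches the exposed face, and with the R catalyst this model (the mirror image of the S catalyst and acetophenone case that gives the R alcohol) leads to the 3S allylic alcohol by 1,2-reduction.

Step 19
Reactants: 33 (3S,6R)-allylic alcohol; 34 tiglic acid [(E)-2-methylbut-2-enoic acid]
Product: 36 (3S,6R)-3-tigloyloxy-13-(triisopropylsilyloxy)germacra-1(10)Z,4E,7(11)-trien-12,6-olide, via mixed anhydride 35 (not isolated)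
Conditions: 34, 2,4,6-trichlorobenzoyl chloride, Et3N, toluene, rt; 33, 4-(dimethylamino)pyridine, 0 °C → rt
Reagents that add atoms: none
Why: Yamaguchi esterification through mixed anhydride 35 acylates hindered secondary alcohols at or below room temperature with retention at C3, and the E geometry of the tigloyl group is the stable one.

Step 20
Reactants: 36 tiglate with C13 silyl ether
Product: 37 (3S,6R)-13-hydroxy-3-tigloyloxygermacra-1(10)Z,4E,7(11)-trien-12,6-olide
Conditions: HF·pyridine, pyridine, THF, 0 °C → rt
Reagents that add atoms: none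
Why: Fluoride-mediated desilylation with pyridine-buffered HF is slightly acidic, so the acidic C6–H of the butenolide and the two acyl–oxygen bonds are not endangered as they would be by a basic fluoride source.

Step 21
Reactants: 37 C13 alcohol
Product: 38 CNP0198881.1, (3S,6R)-13-acetoxy-3-tigloyloxygermacra-1(10)Z,4E,7(11)-trien-12,6-olide
Conditions: Ac2O, pyridine, 4-(dimethylamino)pyridine (cat.), CH2Cl2, 0 °C
Reagents that add atoms: acetic anhydride, CC(=O)OC(C)=O
Why: Acetylation of the primary allylic alcohol with acetic anhydride and pyridine is fast at 0 °C and completes the target.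

Compound list
1 | propargyl alcohol | C#CCO | starting material
2 | triisopropyl(prop-2-yn-1-yloxy)silane | C#CCO[Si](C(C)C)(C(C)C)C(C)C | intermediate
3 | ethyl but-2-ynoate | CC#CC(=O)OCC | starting material
4 | ethyl 2-cuprio-3-(tributylstannyl)but-2-enoate, Cu and Sn cis (not isolated) | CCOC(=O)/C([Cu])=C(\C)[Sn](CCCC)(CCCC)CCCC | intermediate
5 | ethyl (E)-3-(tributylstannyl)but-2-enoate | CCOC(=O)/C=C(\C)[Sn](CCCC)(CCCC)CCCC | intermediate
6 | (E)-N-methoxy-N-methyl-3-(tributylstannyl)but-2-enamide | CON(C)C(=O)/C=C(\C)[Sn](CCCC)(CCCC)CCCC | intermediate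
7 | lithium 3-(triisopropylsilyloxy)prop-1-yn-1-ide (not isolated) | [Li]C#CCO[Si](C(C)C)(C(C)C)C(C)C | intermediate
8 | lithium alkoxide adduct of 7 and 6 (not isolated) | [Li]OC(/C=C(\C)[Sn](CCCC)(CCCC)CCCC)(C#CCO[Si](C(C)C)(C(C)C)C(C)C)N(C)OC | intermediate
9 | (E)-2-(tributylstannyl)-7-(triisopropylsilyloxy)hept-2-en-5-yn-4-one | O=C(/C=C(\C)[Sn](CCCC)(CCCC)CCCC)C#CCO[Si](C(C)C)(C(C)C)C(C)C | intermediate
10 | 9-borabicyclo[3.3.1]nonan-9-yl ether of 11 (not isolated) | C1CC2CCCC(C1)B2O[C@H](/C=C(\C)[Sn](CCCC)(CCCC)CCCC)C#CCO[Si](C(C)C)(C(C)C)C(C)C | intermediate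
11 | (2E,4R)-2-(tributylstannyl)-7-(triisopropylsilyloxy)hept-2-en-5-yn-4-ol | O[C@H](/C=C(\C)[Sn](CCCC)(CCCC)CCCC)C#CCO[Si](C(C)C)(C(C)C)C(C)C | intermediate
12 | 4-methylanisole | COc1ccc(C)cc1 | starting material
13 | 1-methoxy-4-methylcyclohexa-1,4-diene | COC1=CCC(C)=CC1 | intermediate
14 | methyl (Z)-6-hydroperoxy-6-methoxy-4-methylhex-3-enoate (not isolated) | COC(=O)C/C=C(/C)CC(OC)OO | intermediate
15 | methyl (Z)-4-methyl-6-oxohex-3-enoate (not isolated) | COC(=O)C/C=C(/C)CC=O | intermediate
16 | methyl (Z)-6-hydroxy-4-methylhex-3-enoate | COC(=O)C/C=C(/C)CCO | intermediate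
17 | methyl (Z)-6-bromo-4-methylhex-3-enoate | COC(=O)C/C=C(/C)CCBr | intermediate
18 | (Z)-6-bromo-4-methylhex-3-en-1-ol | OCC/C=C(/C)CCBr | intermediate
19 | (Z)-[(6-bromo-4-methylhex-3-en-1-yl)oxy](tert-butyl)dimethylsilane | CC(C)(C)[Si](C)(C)OCC/C=C(/C)CCBr | intermediate
20 | [(3Z)-6-(tert-butyldimethylsilyloxy)-3-methylhex-3-en-1-yl]magnesium bromide | Br[Mg]CC/C(C)=C\CCO[Si](C)(C)C(C)(C)C | intermediate
21 | carbon dioxide | O=C=O | starting material
22 | bromomagnesium alkoxide of 11 (not isolated) | Br[Mg]O[C@H](/C=C(\C)[Sn](CCCC)(CCCC)CCCC)C#CCO[Si](C(C)C)(C(C)C)C(C)C | intermediate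
23 | oxamagnesacycle, ring O–C6–C7=C11–Mg (not isolated) | [Mg]1O[C@H](/C=C(\C)[Sn](CCCC)(CCCC)CCCC)C(CC/C(C)=C\CCO[Si](C)(C)C(C)(C)C)=C1CO[Si](C(C)C)(C(C)C)C(C)C | intermediate
24 | magnesium carboxylate alkoxide (not isolated) | O=C1O[Mg]O[C@H](/C=C(\C)[Sn](CCCC)(CCCC)CCCC)C(CC/C(C)=C\CCO[Si](C)(C)C(C)(C)C)=C1CO[Si](C(C)C)(C(C)C)C(C)C | intermediate
25 | (Z)-γ-hydroxy enoic acid, CO2H cis to C6 (not isolated) | OC(=O)/C(CO[Si](C(C)C)(C(C)C)C(C)C)=C(/CC/C(C)=C\CCO[Si](C)(C)C(C)(C)C)[C@H](O)/C=C(\C)[Sn](CCCC)(CCCC)CCCC | intermediate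
26 | (5R)-4-[(3Z)-6-(tert-butyldimethylsilyloxy)-3-methylhex-3-en-1-yl]-5-[(1E)-2-(tributylstannyl)prop-1-en-1-yl]-3-[(triisopropylsilyloxy)methyl]furan-2(5H)-one | CC(C)[Si](C(C)C)(C(C)C)OCC1=C(CC/C(C)=C\CCO[Si](C)(C)C(C)(C)C)[C@@H](/C=C(\C)[Sn](CCCC)(CCCC)CCCC)OC1=O | intermediate
27 | (1E)-2-iodoprop-1-en-1-yl analogue of 26 | CC(C)[Si](C(C)C)(C(C)C)OCC1=C(CC/C(C)=C\CCO[Si](C)(C)C(C)(C)C)[C@@H](/C=C(\C)I)OC1=O | intermediate
28 | C3 primary alcohol from 27 | CC(C)[Si](C(C)C)(C(C)C)OCC1=C(CC/C(C)=C\CCO)[C@@H](/C=C(\C)I)OC1=O | intermediate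
29 | C3 aldehyde (iodo aldehyde) | CC(C)[Si](C(C)C)(C(C)C)OCC1=C(CC/C(C)=C\CC=O)[C@@H](/C=C(\C)I)OC1=O | intermediate
30 | alkenylchromium dichloride from 29 (not isolated) | CC(C)[Si](C(C)C)(C(C)C)OCC1=C(CC/C(C)=C\CC=O)[C@@H](/C=C(\C)[Cr](Cl)Cl)OC1=O | intermediate
31 | (6R)-3-hydroxy-13-(triisopropylsilyloxy)germacra-1(10)Z,4E,7(11)-trien-12,6-olide, C3 epimers | OC1C/C=C(/C)CCC2=C(CO[Si](C(C)C)(C(C)C)C(C)C)C(=O)O[C@@H]2/C=C/1C | intermediate
32 | (6R)-3-oxo-13-(triisopropylsilyloxy)germacra-1(10)Z,4E,7(11)-trien-12,6-olide | O=C1C/C=C(/C)CCC2=C(CO[Si](C(C)C)(C(C)C)C(C)C)C(=O)O[C@@H]2/C=C/1C | intermediate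
33 | (3S,6R)-3-hydroxy-13-(triisopropylsilyloxy)germacra-1(10)Z,4E,7(11)-trien-12,6-olide | O[C@H]1C/C=C(/C)CCC2=C(CO[Si](C(C)C)(C(C)C)C(C)C)C(=O)O[C@@H]2/C=C/1C | intermediate
34 | tiglic acid | C/C=C(\C)C(=O)O | starting material
35 | tiglic 2,4,6-trichlorobenzoic anhydride (not isolated) | C/C=C(\C)C(=O)OC(=O)c1c(Cl)cc(Cl)cc1Cl | intermediate
36 | (3S,6R)-3-tigloyloxy-13-(triisopropylsilyloxy)germacra-1(10)Z,4E,7(11)-trien-12,6-olide | C/C=C(\C)C(=O)O[C@H]1C/C=C(/C)CCC2=C(CO[Si](C(C)C)(C(C)C)C(C)C)C(=O)O[C@@H]2/C=C/1C | intermediate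
37 | (3S,6R)-13-hydroxy-3-tigloyloxygermacra-1(10)Z,4E,7(11)-trien-12,6-olide | C/C=C(\C)C(=O)O[C@H]1C/C=C(/C)CCC2=C(CO)C(=O)O[C@@H]2/C=C/1C | intermediate
38 | CNP0198881.1 | C/C=C(\C)C(=O)O[C@H]1C/C=C(/C)CCC2=C(COC(C)=O)C(=O)O[C@@H]2/C=C/1C | target

Total step count: 21. Longest linear sequence: 16 steps (steps 6 to 21, from 4-methylanisole).

Steps most likely to fail

Step 12. On a secondary, internal alkynol the carbomagnesiation may be slow. Regiocontrol may erode because C13 also bears oxygen. The alkenylmagnesium may expel silyloxide by β-elimination to an allene before CO2 arrives.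
- The fallback sets out from 6 and 20 and comes back at 26. It lets the polarity of an ynoate, not a chelate, fix the regiochemistry, and it brings C13 in last.
- Reduction of 6 with i-Bu2AlH gives (E)-3-(tributylstannyl)but-2-enal F1.
- Methyl propiolate is added to F1 with Me2Zn and the ProPhenol ligand (2,6-bis{[2-(hydroxydiphenylmethyl)pyrrolidin-1-yl]methyl}-4-methylphenol), used in the enantiomeric form that delivers the R carbinol. This gives methyl (4R,5E)-4-hydroxy-6-(tributylstannyl)hept-5-en-2-ynoate F2, in which C12 already sits on C11.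
- After deprotonation of the hydroxyl with MeMgBr, the organocopper reagent from 20 and CuBr·SMe2 adds syn at −78 °C (C8 to C7).
- The α-metallated enoate is trapped by formaldehyde in the presence of Et2AlCl (C11–C13).
- After a syn addition the ester lies cis to the C6 oxygen, so it lactonises on work-up to the 13-hydroxy butenolide F3. Silylation with TIPSCl and imidazole gives 26.
- No oxygen stands β to the metal while C7–C8 is formed.

Step 16. Strain in the ten-membered ring may divert the alkenylchromium species to oligomers or to simple protonation. The aldehyde may also lose its β,γ-double bond to conjugation during the slow addition.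
- The fallback sets out from 26 and comes back at 32. It uses the stannane itself in an acylative ring closure, so that steps 13 to 17 are bypassed.
- Pyridine-buffered HF·pyridine removes the smaller silyl group to give the stannyl alcohol F4.
- Dess–Martin oxidation gives the stannyl aldehyde F5.
- NaClO2, NaH2PO4 and 2-methylbut-2-ene give the stannyl acid F6.
- 4-Methylbenzenethiol with N-(3-dimethylaminopropyl)-N′-ethylcarbodiimide gives the S-(4-methylphenyl) thioester F7.
- A Liebeskind–Srogl coupling of thioester and stannane (Pd2(dba)3, tri(2-furyl)phosphine, CuOP(O)Ph2, THF, high dilution) forms C3–C4 directly at the ketone level under neutral conditions.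

Step 18. The conformation of the ten-membered ring exposes one face of the ketone and may override the catalyst, giving poor or reversed facial selectivity. The doubly activated C6–H of the enone may also enolise if the reduction is slow.
- The fallback sets out from 32 and comes back at 36. It accepts substrate control and corrects C3 during esterification.
- Luche reduction (NaBH4, CeCl3·7H2O, MeOH, −78 °C) by peripheral attack should give the (3R,6R)-allylic alcohol F8.
- A Mitsunobu reaction of F8 with tiglic acid 34 (PPh3, diisopropyl azodicarboxylate, toluene, 0 °C) installs the tiglate with inversion to 3S.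

Further compounds
F1 | step 12 | (E)-3-(tributylstannyl)but-2-enal | O=C/C=C(\C)[Sn](CCCC)(CCCC)CCCC
F2 | step 12 | methyl (4R,5E)-4-hydroxy-6-(tributylstannyl)hept-5-en-2-ynoate | COC(=O)C#C[C@H](O)/C=C(\C)[Sn](CCCC)(CCCC)CCCC
F3 | step 12 | (5R)-4-[(3Z)-6-(tert-butyldimethylsilyloxy)-3-methylhex-3-en-1-yl]-3-(hydroxymethyl)-5-[(1E)-2-(tributylstannyl)prop-1-en-1-yl]furan-2(5H)-one | OCC1=C(CC/C(C)=C\CCO[Si](C)(C)C(C)(C)C)[C@@H](/C=C(\C)[Sn](CCCC)(CCCC)CCCC)OC1=O
F4 | step 16 | stannyl alcohol, 26 with free C3–OH | CC(C)[Si](C(C)C)(C(C)C)OCC1=C(CC/C(C)=C\CCO)[C@@H](/C=C(\C)[Sn](CCCC)(CCCC)CCCC)OC1=O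
F5 | step 16 | stannyl aldehyde, C3 as CHO | CC(C)[Si](C(C)C)(C(C)C)OCC1=C(CC/C(C)=C\CC=O)[C@@H](/C=C(\C)[Sn](CCCC)(CCCC)CCCC)OC1=O
F6 | step 16 | stannyl acid, C3 as CO2H | CC(C)[Si](C(C)C)(C(C)C)OCC1=C(CC/C(C)=C\CC(=O)O)[C@@H](/C=C(\C)[Sn](CCCC)(CCCC)CCCC)OC1=O
F7 | step 16 | S-(4-methylphenyl) thioester of F6 | CC(C)[Si](C(C)C)(C(C)C)OCC1=C(CC/C(C)=C\CC(=O)Sc2ccc(C)cc2)[C@@H](/C=C(\C)[Sn](CCCC)(CCCC)CCCC)OC1=O
F8 | step 18 | (3R,6R)-3-hydroxy-13-(triisopropylsilyloxy)germacra-1(10)Z,4E,7(11)-trien-12,6-olide | O[C@@H]1C/C=C(/C)CCC2=C(CO[Si](C(C)C)(C(C)C)C(C)C)C(=O)O[C@@H]2/C=C/1C
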